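Readings and results stem from a simulated flask with constants of no real substance, noise included.

**Capture ratio.** One ratio serves us here: the first end groups turned into links and isomer of the product, as a fraction of the second end groups charged. This is the capture, 45.0% at the last winter reading.

- winter: first end groups 0.18 M (fed, over 10 s); second end groups 0.162 M; third end groups 0.090 M; run made earlier
- flask: first end groups 0.18 M (fed, over 10 s); second end groups 0.162 M; third end groups 0.180 M; time 50 min

winter run (percent of the first end groups charged)

| time / min | links / % | isomer of the product / % | first end groups / % |
|---|---|---|---|
| 1.00 | 26.3 | 5.2 | 68.4 |
| 2.00 | 30.9 | 6.8 | 62.4 |
| 3.00 | 32.1 | 7.6 | 60.6 |
| 4.00 | 32.4 | 7.6 | 60.3 |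
| 5.00 | 33.0 | 7.5 | 60.3 |

(each reading ± 0.3 percentage points)

- the analysis behind the earlier runs scatters by 0.3 percentage points, standard deviation
- the reaction counts as stopped when no species that holds the first end groups changes by six tenths of a point or more over the second half of the time

- at 50 min, what has stopped the reaction, if anything has (all of the first end groups has reacted / forward and back rates have come level / the second end groups has run out first / it is still moving)
- the links standing at 50 min, as a percentage of the first end groups charged
- the isomer of the product standing at 50 min, as a percentage of the first end groups charged

**Reading it.** The winter readings level off from about 3.00 min, and they cannot tell a level balance from a spent reagent. We commit to the second reading: the second end groups are the limiting reagent, and the remaining 55.0% of them left by a path the readings do not show.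

**Testing it.** The flask has the winter charges of first and second end groups, so an unchanged capture gives 40.5% of the first end groups charged in links and isomer. But the flask holds twice the third end groups. If they alone take the loss, the odds of capture halve, and the share falls to 26.1%. So one number is not enough, and we take the middle, 33.3%, with the second end groups again used up.

**The forecast.** For this flask it gave 27.6% links and 6.3% isomer, and as the stop forward and back rates have come level: “it is an equilibrium, not a run-out”.

**The flask.** At 50 min the flask stands at 28.4% links and 6.52% isomer. What stopped it: the second end groups has run out first, with 0% of their charge left.

    first end groups + second end groups → links (k = 0.120 /M/s)
    second end groups + third end groups → links of the second sort (k = 0.0590 /M/s)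
    2 second end groups → homo dimer (k = 0.0960 /M/s)
    links ⇌ isomer of the product (K = 0.230, k = 0.0170 /s)

**Capture again.** The flask's capture is 38.8%, less than the winter value. A neighbour flask with 0.31 M of first end groups captures 50.5%, more than the flask. Within the flask's capture, the isomer of the product is held down in part by its return to links. With that return taken away, the isomer of the product in the flask stands at 34.9% instead of 6.52%.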